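The vessel was closed, stirred and isothermal, and two earlier runs in it were what I had to reason from.

| setting | teal | red | autumn | winter | summer |
|---|---|---|---|---|---|
| electrophile | 0.25 M | 0.25 M | 0.25 M | 0.25 M | 0.25 M |
| nucleophile | 0.31 M | 1.7 M | 0.260 M | 0.530 M | 1.10 M |
| remark | run made earlier | run made earlier |  |  |  |
| time |  |  | 4.0 h | 4.0 h | 4.0 h |

| run | time / min | electrophile / % | target / % |
|---|---|---|---|
| teal | 25.0 | 80.3 | 19.2 |
| teal | 50.0 | 73.3 | 27.8 |
| teal | 80.0 | 67.9 | 31.5 |
| teal | 90.0 | 67.6 | 34.6 |
| teal | 120 | 64.8 | 35.0 |
| red | 25.0 | 48.4 | 51.5 |
| red | 50.0 | 33.5 | 63.3 |
| red | 80.0 | 30.3 | 70.4 |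
| red | 90.0 | 30.3 | 69.2 |
| red | 120 | 26.4 | 73.9 |

(readings scatter by 1 percentage point)

- what may be going on: electrophile + nucleophile -> acid set free + target; 2 nucleophile -> self-condensation product; nucleophile + acid set free <-> protonated nucleophile

- part of the electrophile that has reacted at the end, autumn
- part of the electrophile that has reacted at the end, winter
- part of the electrophile that has reacted at the end, summer
- what raising the concentration of nucleophile from its lowest to its highest value here does to the part of the electrophile that has reacted (changes below 5 percentage points count as none) (it rises / it falls / no change)

At the bench I would call a large nucleophile charge pseudo-first-order. The first red reading gave k′ = 0.0290 min⁻¹, a half-life of 23.9 min, and the rule so put 3.08% of the electrophile left at 120 min, but the reading there was 26.4%. Red was charged at a nucleophile-to-electrophile ratio of 6.80, and even there the rule had passed its border by that reading. I therefore followed the free nucleophile N, which enters the target step at first order and self-condensation at second.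

Each target costs two N if its acid binds one, and each self-condensation costs two. Guessing the two rate constants equal, I had dN/dE = 2(E + N)/E for free concentrations E and N. Integrating until N is gone gave, for charges n and e, a reacted part X = n/(n + 2e). For summer X = 68.8%, and this X, the nucleophile share, was my quantity. It gave 38.3% for teal against 35.2% reacted at the last reading, and 77.3% for red against 73.6%, so I kept the guess. For autumn and winter I reckoned 34.2% and 51.5%.

The forecast differed from my figures: 32%, 47% and 62% for autumn, winter and summer, the last lower than mine. Its trend was: it rises; its words were “Self-condensation blunts the gain, but conversion still rises.”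

Autumn, winter and summer gave 35.2%, 53.0% and 70.1% reacted at 4.0 h; the trend was: it rises, by 35 percentage points.

    electrophile + nucleophile → acid set free + target (k = 0.0420 M⁻¹ min⁻¹)
    2 nucleophile → self-condensation product (k = 0.0360 M⁻¹ min⁻¹)
    nucleophile + acid set free ⇌ protonated nucleophile, settled at all times (K = 20000 M⁻¹)

Summer, with share 68.8% against 70.1%, had 81% of its self-condensation turnover up to 4.0 h behind it by 0.400 h. At 4.0 h summer held 1.7% of its charged nucleophile unbound against 30% of its charged electrophile; the nucleophile, though charged at more than the electrophile, stood as the limiting reagent. For the summer flask with 1.0 M of electrophile, the share gave 35.5%, and the computed flask gave 37.8% reacted at 4.0 h.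

The data were computed for substances that don't exist, and the scatter is random.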